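**Plan**

1. Retrosynthesis: the C13 acetate and the silicon protection come off first. A helper carboxyl on C11 turns C17=C8–C9–C11 into the γ,δ‑unsaturated acid of a Claisen product, so C9–C11 is cut (retro‑Ireland–Claisen) into a C17 allylic alcohol on a cis‑fused Δ8(9)‑decalin and a linalool‑derived C6 acid. The core is then cut at C8–C17 (Stille), C10–C20 (cuprate), back to an anisole (retro‑Birch) and at C4–C19 (hydrovinylation).
2. Forward: ring A is carried intact from 6‑methoxy‑1‑tetralone and ring B is made from its anisole ring by Birch dearomatisation. C20 and C17 are added, the side chain is attached as the C17 ester and moved onto C9 by the [3,3] shift. Decarboxylation, desilylation and acetylation finish.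
3. Stereochemistry: C4 from Ni‑catalysed asymmetric hydrovinylation; C5 from ester‑directed Ir hydrogenation (H syn to C19); C10 from cuprate addition cis to H‑5; C9 from bonding on the convex β face of the cis‑decalin in the rearrangement; C13 from (R)‑linalool.
4. Enabling feature: the exocyclic C8=C17 methylene of ring B next to C9 (allyl unit C17–C8–C9 flanking the C9–C11 bond), together with the folded A/B‑cis ring fusion (C5/C10) that screens the α face of C9.

Key step: step 13

Remark 1: the SMILES corresponds to (4S,5S,9S,10R,13R), an A/B‑cis (5β‑H) labdane with C20, H‑5, the C19 carboxyl and the C9 side chain all on the β face; the route is built for this cis‑fused skeleton.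
Remark 2: labdane numbering is used in the explanations (ring A C1–C5/C10, ring B C5–C10, side chain C11–C16, C17 exocyclic methylene, C18 4α‑methyl, C19 carboxyl, C20 10‑methyl); β is the face of C20.

**Route**

Step 1
Reactants: 1 6‑methoxy‑3,4‑dihydronaphthalen‑1(2H)‑one (6‑methoxy‑1‑tetralone)
Product: 2 6‑methoxy‑1‑methylidene‑1,2,3,4‑tetrahydronaphthalene
Conditions: Ph3PCH3Br, KOtBu, THF, 0 °C → rt
Reagents that add atoms: methyltriphenylphosphonium bromide, C[P+](c1ccccc1)(c1ccccc1)c1ccccc1.[Br-]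
Why: Wittig methylenation of the aryl ketone with the non‑stabilised ylide should give the 1,1‑disubstituted vinylarene; no stereocentre is formed.

Step 2
Reactants: 2 6‑methoxy‑1‑methylidene‑1,2,3,4‑tetrahydronaphthalene
Product: 3 (R)‑1‑ethenyl‑6‑methoxy‑1‑methyl‑1,2,3,4‑tetrahydronaphthalene
Conditions: ethylene (1 atm), [(allyl)NiBr]2 (cat.), BINOL‑derived phosphoramidite of bis(1‑phenylethyl)amine (cat., antipode chosen to give (R)‑3), NaBArF4, CH2Cl2, −70 °C
Reagents that add atoms: ethylene, C=C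
Why: Ni‑hydride‑catalysed asymmetric hydrovinylation of a 1‑methylidene‑tetralin, in which Markovnikov Ni–H addition gives the tertiary benzylic nickel species and ethylene insertion/β‑hydride elimination should create the quaternary C4 with the enantioface chosen by the ligand.

Step 3
Reactants: 3 (R)‑1‑ethenyl‑6‑methoxy‑1‑methyl‑1,2,3,4‑tetrahydronaphthalene
Product: 5 (S)‑6‑methoxy‑1‑methyl‑1,2,3,4‑tetrahydronaphthalene‑1‑carboxylic acid, via aldehyde 4 (not isolated)
Conditions: O3, CH2Cl2–MeOH, −78 °C (dye end point); Me2S; then NaClO2, NaH2PO4, 2‑methyl‑2‑butene, t‑BuOH–H2O, rt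
Reagents that add atoms: ozone, [O-][O+]=O; sodium chlorite, [Na+].[O-]Cl=O
Why: ozonolysis of the only alkene (the anisole ring reacts far more slowly at −78 °C) followed by Pinnick oxidation of the non‑enolisable aldehyde should give the acid with the quaternary centre untouched (R→S is only a CIP change).

Step 4
Reactants: 5 (S)‑6‑methoxy‑1‑methyl‑1,2,3,4‑tetrahydronaphthalene‑1‑carboxylic acid
Product: 7 (S)‑1‑methyl‑6‑oxo‑1,2,3,4,5,6,7,8‑octahydronaphthalene‑1‑carboxylic acid, via dihydroanisole 6 (not isolated)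
Conditions: Li, NH3(l), THF, t‑BuOH, −78 → −33 °C; NH4Cl; then (CO2H)2, MeOH–H2O, rt
Reagents that add atoms: water, O
Why: Birch reduction of the anisole ring (the carboxylate is inert) should give the 2,5‑dihydroanisole with the tetrasubstituted C5=C10 alkene, and mild oxalic acid hydrolysis of the enol ether should unveil the C8 ketone without moving the alkene into conjugation.

Step 5
Reactants: 7 (S)‑1‑methyl‑6‑oxo‑1,2,3,4,5,6,7,8‑octahydronaphthalene‑1‑carboxylic acid
Product: 8 2‑(trimethylsilyl)ethyl (S)‑1‑methyl‑6‑oxo‑1,2,3,4,5,6,7,8‑octahydronaphthalene‑1‑carboxylate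
Conditions: Me3SiCH2CH2OH, PPh3, DIAD, THF, 0 °C → rt
Reagents that add atoms: 2‑(trimethylsilyl)ethanol, C[Si](C)(C)CCO
Why: Mitsunobu esterification, in which the hindered carboxylate is the nucleophile toward the activated primary alcohol, should proceed under neutral conditions that leave the β,γ‑enone unconjugated and gives a fluoride‑labile ester that serves as directing group in step 6.

Step 6
Reactants: 8 2‑(trimethylsilyl)ethyl (S)‑1‑methyl‑6‑oxo‑1,2,3,4,5,6,7,8‑octahydronaphthalene‑1‑carboxylate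
Product: 9 2‑(trimethylsilyl)ethyl (1S,4aR,8aS)‑1‑methyl‑6‑oxodecahydronaphthalene‑1‑carboxylate
Conditions: H2 (1–50 bar), [Ir(cod)(PCy3)(py)]PF6 (5–10 mol %), CH2Cl2, rt
Reagents that add atoms: none
Why: ester‑directed homogeneous hydrogenation with the cationic iridium catalyst, which reduces tetrasubstituted alkenes, should deliver both hydrogens to the face of C5=C10 that carries the coordinating C19 carbonyl, so that H‑5 (and the transient H‑10) end up cis to the ester.

Step 7
Reactants: 9 2‑(trimethylsilyl)ethyl (1S,4aR,8aS)‑1‑methyl‑6‑oxodecahydronaphthalene‑1‑carboxylate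
Product: 11 2‑(trimethylsilyl)ethyl (1S,8aS)‑1‑methyl‑6‑oxo‑1,2,3,4,6,7,8,8a‑octahydronaphthalene‑1‑carboxylate, via silyl enol ether 10 (not isolated)
Conditions: TMSOTf, Et3N, CH2Cl2, 0 °C; then Pd(OAc)2 (cat.), O2 (1 atm), DMSO, rt
Reagents that add atoms: none
Why: Saegusa–Ito dehydrogenation through the silyl enol ether, which for a cis‑fused 2‑decalone‑type ketone should form toward the ring fusion (C9), gives the C9=C10 enone while the C5 stereocentre set in step 6 is retained.

Step 8
Reactants: 11 2‑(trimethylsilyl)ethyl (1S,8aS)‑1‑methyl‑6‑oxo‑1,2,3,4,6,7,8,8a‑octahydronaphthalene‑1‑carboxylate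
Product: 13 2‑(trimethylsilyl)ethyl (1S,4aS,8aS)‑1,4a‑dimethyl‑6‑(trifluoromethylsulfonyloxy)‑1,2,3,4,4a,7,8,8a‑octahydronaphthalene‑1‑carboxylate, via lithium enolate 12 (not isolated)
Conditions: Me2CuLi (MeLi, CuI), Et2O, 0 °C; then N‑(5‑chloro‑2‑pyridyl)triflimide, THF, −78 °C → rt
Reagents that add atoms: lithium dimethylcuprate, [Li+].C[Cu-]C; N‑(5‑chloropyridin‑2‑yl)bis(trifluoromethanesulfonyl)imide, FC(F)(F)S(=O)(=O)N(c1ccc(Cl)cn1)S(=O)(=O)C(F)(F)F
Why: cuprate conjugate addition to the β,β‑disubstituted enone (as with isophorone‑type enones) followed by O‑triflation of the regiospecific C8(C9) enolate should place the methyl on C10 cis to H‑5 (axial attack anti to the C5–C4 bond; the opposite face would set C20 1,3‑diaxial to the 4α‑methyl), giving the cis ring fusion and the alkenyl triflate in one flask.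

Step 9
Reactants: 13 2‑(trimethylsilyl)ethyl (1S,4aS,8aS)‑1,4a‑dimethyl‑6‑(trifluoromethylsulfonyloxy)‑1,2,3,4,4a,7,8,8a‑octahydronaphthalene‑1‑carboxylate
Product: 14 2‑(trimethylsilyl)ethyl (1S,4aR,8aS)‑6‑(hydroxymethyl)‑1,4a‑dimethyl‑1,2,3,4,4a,7,8,8a‑octahydronaphthalene‑1‑carboxylate
Conditions: Bu3SnCH2OH, Pd(PPh3)4 (cat.), LiCl, 1,4‑dioxane, 100 °C
Reagents that add atoms: (tributylstannyl)methanol, CCCC[Sn](CCCC)(CCCC)CO
Why: Stille coupling of the alkenyl triflate with the hydroxymethylstannane should install C17 as the primary allylic alcohol on C8 without touching any stereocentre (4aS→4aR is only a CIP change).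

Step 10
Reactants: 15 (R)‑(−)‑linalool [(3R)‑3,7‑dimethylocta‑1,6‑dien‑3‑ol]
Product: 16 (R)‑triethyl[(3,7‑dimethylocta‑1,6‑dien‑3‑yl)oxy]silane
Conditions: TESOTf, 2,6‑lutidine, CH2Cl2, −78 → 0 °C
Reagents that add atoms: triethylsilyl trifluoromethanesulfonate, CC[Si](CC)(CC)OS(=O)(=O)C(F)(F)F
Why: silylation of the tertiary allylic alcohol with the silyl triflate should protect the C13 oxygen with retention, since the C–O bond is not involved.

Step 11
Reactants: 16 (R)‑triethyl[(3,7‑dimethylocta‑1,6‑dien‑3‑yl)oxy]silane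
Product: 18 (R)‑4‑methyl‑4‑(triethylsilyloxy)hex‑5‑enoic acid, via aldehyde 17 (not isolated)
Conditions: O3, CH2Cl2–MeOH, −78 °C (Sudan Red 7B end point); Me2S; then NaClO2, NaH2PO4, 2‑methyl‑2‑butene, t‑BuOH–H2O, rt
Reagents that add atoms: ozone, [O-][O+]=O; sodium chlorite, [Na+].[O-]Cl=O
Why: chemoselective ozonolysis of the electron‑rich trisubstituted alkene in the presence of the monosubstituted vinyl group, followed by Pinnick oxidation, should give the C6 acid whose α‑carbon is the future C11; the stereocentre is not involved.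

Step 12
Reactants: 14 2‑(trimethylsilyl)ethyl (1S,4aR,8aS)‑6‑(hydroxymethyl)‑1,4a‑dimethyl‑1,2,3,4,4a,7,8,8a‑octahydronaphthalene‑1‑carboxylate; 18 (R)‑4‑methyl‑4‑(triethylsilyloxy)hex‑5‑enoic acid
Product: 19 2‑(trimethylsilyl)ethyl (1S,4aR,8aS)‑1,4a‑dimethyl‑6‑({[(4R)‑4‑methyl‑4‑(triethylsilyloxy)hex‑5‑enoyl]oxy}methyl)‑1,2,3,4,4a,7,8,8a‑octahydronaphthalene‑1‑carboxylate
Conditions: EDC·HCl, DMAP, CH2Cl2, rt
Reagents that add atoms: none
Why: Steglich‑type carbodiimide esterification of the unhindered primary allylic alcohol should build the temporary C17–O–CO–C11 tether that the key step needs.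

Step 13
Reactants: 19 2‑(trimethylsilyl)ethyl (1S,4aR,8aS)‑1,4a‑dimethyl‑6‑({[(4R)‑4‑methyl‑4‑(triethylsilyloxy)hex‑5‑enoyl]oxy}methyl)‑1,2,3,4,4a,7,8,8a‑octahydronaphthalene‑1‑carboxylate
Product: 22 2‑(trimethylsilyl)ethyl (4S,5S,9S,10S,13R)‑11‑carboxy‑13‑(triethylsilyloxy)labda‑8(17),14‑dien‑19‑oate (C11 epimers), via silyl ketene acetal 20 (not isolated), via trimethylsilyl ester 21 (not isolated)
Conditions: LDA, TMSCl, Et3N, THF, −78 °C → rt, then 60 °C; aq. citric acid (pH 4–5) work‑up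
Reagents that add atoms: none
Why: Kinetic deprotonation at C11 (the only α‑C–H, since the C19 ester sits on quaternary C4) and O‑silylation give ketene acetal 20, which should undergo a concerted suprafacial [3,3]‑sigmatropic shift through a six‑membered chair array O–C17–C8=C9···C11=C(O)2: C11 bonds to C9, the C17–O bond breaks and the ring alkene becomes the exocyclic C8=C17 methylene. The closest known reaction type is the Ireland–Claisen rearrangement of primary allylic esters of cyclohex‑1‑enylmethanols, which forms congested bonds next to quaternary carbons because it is intramolecular. No ring is closed: the cyclic array exists only in the transition state and the ester tether is consumed, leaving the C11 carboxyl as the only helper. The new stereocentre C9 is substrate‑controlled: in the cis‑fused decalin, ring B should react in the half‑chair with the C10–C1 bond pseudoaxial on the concave α face, so C11 is delivered axially to the convex β face of C9, anti to C10–C1 and cis to C20 and H‑5, while ring A (C1 and the C4 substituents) screens the α face; C11 is also stereogenic but is erased in step 14. The step needs site‑selective enolisation, C9‑versus‑C17 regiocontrol and β‑face selectivity, which are secured respectively by the single enolisable ester, by the pericyclic array (only the C17–C8=C9 allyl unit is present) and by the A/B‑cis ring fusion.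

Step 14
Reactants: 22 2‑(trimethylsilyl)ethyl (4S,5S,9S,10S,13R)‑11‑carboxy‑13‑(triethylsilyloxy)labda‑8(17),14‑dien‑19‑oate (C11 epimers)
Product: 24 2‑(trimethylsilyl)ethyl (4S,5S,9S,10R,13R)‑13‑(triethylsilyloxy)labda‑8(17),14‑dien‑19‑oate, via thiohydroxamate ester 23 (not isolated)
Conditions: N‑hydroxypyridine‑2‑thione, DCC, DMAP (cat.), CH2Cl2, rt, dark; then t‑BuSH, hν (W lamp), rt
Reagents that add atoms: none
Why: Barton reductive decarboxylation (radical chain) should convert the thiohydroxamate ester into the secondary C11 radical, which takes hydrogen from the thiol faster than any 3‑exo, 4‑exo or 5‑endo closure onto the alkenes, removing the helper carboxyl and the C11 stereocentre.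

Step 15
Reactants: 24 2‑(trimethylsilyl)ethyl (4S,5S,9S,10R,13R)‑13‑(triethylsilyloxy)labda‑8(17),14‑dien‑19‑oate
Product: 25 (4S,5S,9S,10R,13R)‑13‑hydroxylabda‑8(17),14‑dien‑19‑oic acid
Conditions: TBAF, THF, rt → 45 °C; aq. NH4Cl
Reagents that add atoms: none
Why: fluoride should cleave both silicon groups, the 2‑(trimethylsilyl)ethyl ester by β‑elimination (ethene and Me3SiF) and the tertiary triethylsilyl ether by desilylation, under non‑acidic conditions that spare the exocyclic alkene and the tertiary allylic alcohol.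

Step 16
Reactants: 25 (4S,5S,9S,10R,13R)‑13‑hydroxylabda‑8(17),14‑dien‑19‑oic acid
Product: 27 (4S,5S,9S,10R,13R)‑13‑acetoxylabda‑8(17),14‑dien‑19‑oic acid (target), via mixed anhydride 26 (not isolated)
Conditions: Ac2O, Et3N, DMAP, CH2Cl2, rt → 35 °C; then aq. NaHCO3–THF, rt
Reagents that add atoms: acetic anhydride, CC(=O)OC(C)=O
Why: DMAP‑catalysed acetylation should esterify the tertiary allylic alcohol, while the carboxyl is only transiently converted into the mixed anhydride, which the bicarbonate work‑up hydrolyses at the unhindered acetyl carbonyl without touching the tertiary acetate.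

**Compound list**

1 | 6‑methoxy‑3,4‑dihydronaphthalen‑1(2H)‑one | COc1ccc2c(c1)CCCC2=O | starting material
2 | 6‑methoxy‑1‑methylidene‑1,2,3,4‑tetrahydronaphthalene | COc1ccc2c(c1)CCCC2=C | intermediate
3 | (R)‑1‑ethenyl‑6‑methoxy‑1‑methyl‑1,2,3,4‑tetrahydronaphthalene | COc1ccc2c(c1)CCC[C@]2(C)C=C | intermediate
4 | (S)‑6‑methoxy‑1‑methyl‑1,2,3,4‑tetrahydronaphthalene‑1‑carbaldehyde | COc1ccc2c(c1)CCC[C@]2(C)C=O | intermediate (not isolated)
5 | (S)‑6‑methoxy‑1‑methyl‑1,2,3,4‑tetrahydronaphthalene‑1‑carboxylic acid | COc1ccc2c(c1)CCC[C@]2(C)C(=O)O | intermediate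
6 | (S)‑6‑methoxy‑1‑methyl‑1,2,3,4,5,8‑hexahydronaphthalene‑1‑carboxylic acid | COC1=CCC2=C(C1)CCC[C@]2(C)C(=O)O | intermediate (not isolated)
7 | (S)‑1‑methyl‑6‑oxo‑1,2,3,4,5,6,7,8‑octahydronaphthalene‑1‑carboxylic acid | O=C1CCC2=C(C1)CCC[C@]2(C)C(=O)O | intermediate
8 | 2‑(trimethylsilyl)ethyl (S)‑1‑methyl‑6‑oxo‑1,2,3,4,5,6,7,8‑octahydronaphthalene‑1‑carboxylate | O=C1CCC2=C(C1)CCC[C@]2(C)C(=O)OCC[Si](C)(C)C | intermediate
9 | 2‑(trimethylsilyl)ethyl (1S,4aR,8aS)‑1‑methyl‑6‑oxodecahydronaphthalene‑1‑carboxylate (cis‑fused; H‑5, H‑10 and ester on one face) | O=C1CC[C@H]2[C@@H](C1)CCC[C@]2(C)C(=O)OCC[Si](C)(C)C | intermediate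
10 | trimethylsilyl enol ether of 9 (C8=C9 enol ether) | C1=C(O[Si](C)(C)C)CC[C@H]2[C@@H]1CCC[C@]2(C)C(=O)OCC[Si](C)(C)C | intermediate (not isolated)
11 | 2‑(trimethylsilyl)ethyl (1S,8aS)‑1‑methyl‑6‑oxo‑1,2,3,4,6,7,8,8a‑octahydronaphthalene‑1‑carboxylate | O=C1CC[C@H]2C(=C1)CCC[C@]2(C)C(=O)OCC[Si](C)(C)C | intermediate
12 | lithium C8(C9)‑enolate of the 10β‑methyl cis‑decalone | C1=C(O[Li])CC[C@H]2[C@]1(C)CCC[C@]2(C)C(=O)OCC[Si](C)(C)C | intermediate (not isolated)
13 | 2‑(trimethylsilyl)ethyl (1S,4aS,8aS)‑1,4a‑dimethyl‑6‑(trifluoromethylsulfonyloxy)‑1,2,3,4,4a,7,8,8a‑octahydronaphthalene‑1‑carboxylate | C1=C(OS(=O)(=O)C(F)(F)F)CC[C@H]2[C@]1(C)CCC[C@]2(C)C(=O)OCC[Si](C)(C)C | intermediate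
14 | 2‑(trimethylsilyl)ethyl (1S,4aR,8aS)‑6‑(hydroxymethyl)‑1,4a‑dimethyl‑1,2,3,4,4a,7,8,8a‑octahydronaphthalene‑1‑carboxylate | C1=C(CO)CC[C@H]2[C@]1(C)CCC[C@]2(C)C(=O)OCC[Si](C)(C)C | intermediate
15 | (R)‑(−)‑linalool | CC(C)=CCC[C@](C)(C=C)O | starting material
16 | (R)‑triethyl[(3,7‑dimethylocta‑1,6‑dien‑3‑yl)oxy]silane | CC(C)=CCC[C@](C)(C=C)O[Si](CC)(CC)CC | intermediate
17 | (R)‑4‑methyl‑4‑(triethylsilyloxy)hex‑5‑enal | O=CCC[C@](C)(C=C)O[Si](CC)(CC)CC | intermediate (not isolated)
18 | (R)‑4‑methyl‑4‑(triethylsilyloxy)hex‑5‑enoic acid | OC(=O)CC[C@](C)(C=C)O[Si](CC)(CC)CC | intermediate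
19 | 2‑(trimethylsilyl)ethyl (1S,4aR,8aS)‑1,4a‑dimethyl‑6‑({[(4R)‑4‑methyl‑4‑(triethylsilyloxy)hex‑5‑enoyl]oxy}methyl)‑1,2,3,4,4a,7,8,8a‑octahydronaphthalene‑1‑carboxylate | C1=C(COC(=O)CC[C@](C)(C=C)O[Si](CC)(CC)CC)CC[C@H]2[C@]1(C)CCC[C@]2(C)C(=O)OCC[Si](C)(C)C | intermediate
20 | trimethylsilyl ketene acetal of 19 (O‑silyl enolate at C11; double‑bond geometry not defined, immaterial) | C1=C(COC(O[Si](C)(C)C)=CC[C@](C)(C=C)O[Si](CC)(CC)CC)CC[C@H]2[C@]1(C)CCC[C@]2(C)C(=O)OCC[Si](C)(C)C | intermediate (not isolated)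
21 | trimethylsilyl ester of acid 22 (C11 epimers) | C=C[C@@](C)(CC(C(=O)O[Si](C)(C)C)[C@H]1C(=C)CC[C@H]2[C@]1(C)CCC[C@]2(C)C(=O)OCC[Si](C)(C)C)O[Si](CC)(CC)CC | intermediate (not isolated)
22 | 2‑(trimethylsilyl)ethyl (4S,5S,9S,10S,13R)‑11‑carboxy‑13‑(triethylsilyloxy)labda‑8(17),14‑dien‑19‑oate (C11 epimers) | C=C[C@@](C)(CC(C(=O)O)[C@H]1C(=C)CC[C@H]2[C@]1(C)CCC[C@]2(C)C(=O)OCC[Si](C)(C)C)O[Si](CC)(CC)CC | intermediate
23 | N‑acyloxypyridine‑2‑thione (thiohydroxamate ester) of 22 | C=C[C@@](C)(CC(C(=O)On1ccccc1=S)[C@H]1C(=C)CC[C@H]2[C@]1(C)CCC[C@]2(C)C(=O)OCC[Si](C)(C)C)O[Si](CC)(CC)CC | intermediate (not isolated)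
24 | 2‑(trimethylsilyl)ethyl (4S,5S,9S,10R,13R)‑13‑(triethylsilyloxy)labda‑8(17),14‑dien‑19‑oate | C=C[C@@](C)(CC[C@H]1C(=C)CC[C@H]2[C@]1(C)CCC[C@]2(C)C(=O)OCC[Si](C)(C)C)O[Si](CC)(CC)CC | intermediate
25 | (4S,5S,9S,10R,13R)‑13‑hydroxylabda‑8(17),14‑dien‑19‑oic acid | C=C[C@@](C)(CC[C@H]1C(=C)CC[C@H]2[C@]1(C)CCC[C@]2(C)C(=O)O)O | intermediate
26 | mixed acetic anhydride of 27 at C19 | C=C[C@@](C)(CC[C@H]1C(=C)CC[C@H]2[C@]1(C)CCC[C@]2(C)C(=O)OC(C)=O)OC(C)=O | intermediate (not isolated)
27 | (4S,5S,9S,10R,13R)‑13‑acetoxylabda‑8(17),14‑dien‑19‑oic acid = (1S,4aR,5S,8aS)‑5‑[(3R)‑3‑acetoxy‑3‑methylpent‑4‑en‑1‑yl]‑1,4a‑dimethyl‑6‑methylidenedecahydronaphthalene‑1‑carboxylic acid | C=C[C@@](C)(CC[C@H]1C(=C)CC[C@H]2[C@]1(C)CCC[C@]2(C)C(=O)O)OC(C)=O | target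

**Step count and risks**

Total step count: 16. Longest linear sequence: 14 (steps 1–9 and 12–16); steps 10–11 make the side‑chain acid.

Steps most likely to fail:

1. Step 13. The risk is incomplete enolisation/silylation followed by a slow shift next to the quaternary C10, or bond formation on the α face of C9. Fallback (intermolecular enolate alkylation plus carbonyl methylenation, from 11 and 18, back at 24): acid 18 would be converted into its N‑acyloxypyridine‑2‑thione F1 and photolysed with iodoform (Barton iododecarboxylation) to (R)‑triethyl[(5‑iodo‑3‑methylpent‑1‑en‑3‑yl)oxy]silane F2. Enone 11 would be treated with Me2CuLi as in step 8, and the regiospecific enolate 12 alkylated in the same flask with F2 (HMPA–THF, 0 °C → rt), again on the convex β face, to give the 17‑nor‑8‑ketone F3. Non‑basic Zn/CH2Br2/TiCl4 methylenation of F3, which should not epimerise the α‑centre C9, would give 24.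

2. Step 6. The risk is hydrogen delivery without facial control (ketone competing with ester coordination), isomerisation of the β,γ‑alkene into conjugation, or no reduction of the tetrasubstituted alkene. Fallback (thermodynamic route, from 8, back at 11, bypassing steps 6 and 7): 8 would be conjugated with DBU (CH2Cl2, rt) to a mixture of 11 and its C5 epimer F4. The two would be separated by chromatography and F4 returned to the DBU equilibration until it is consumed.

3. Step 9. The risk is slow transmetalation of the hydroxymethylstannane, with protodestannylation or reduction of the triflate. Fallback (carbonylation/reduction, from 13, back at 14): Pd(OAc)2/dppp, CO (1 atm), MeOH, Et3N, DMF would give the conjugated methyl ester F5. DIBAL‑H (CH2Cl2, −78 °C) would then reduce this unhindered ester in preference to the neopentyl‑type C19 silylethyl ester to give 14.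

**Further compounds**

F1 | step 13 | N‑acyloxypyridine‑2‑thione of acid 18 | C=C[C@@](C)(CCC(=O)On1ccccc1=S)O[Si](CC)(CC)CC
F2 | step 13 | (R)‑triethyl[(5‑iodo‑3‑methylpent‑1‑en‑3‑yl)oxy]silane | C=C[C@@](C)(CCI)O[Si](CC)(CC)CC
F3 | step 13 | 2‑(trimethylsilyl)ethyl (4S,5S,9R,10S,13R)‑8‑oxo‑13‑(triethylsilyloxy)‑17‑norlabd‑14‑en‑19‑oate | C=C[C@@](C)(CC[C@H]1C(=O)CC[C@H]2[C@]1(C)CCC[C@]2(C)C(=O)OCC[Si](C)(C)C)O[Si](CC)(CC)CC
F4 | step 6 | 2‑(trimethylsilyl)ethyl (1S,8aR)‑1‑methyl‑6‑oxo‑1,2,3,4,6,7,8,8a‑octahydronaphthalene‑1‑carboxylate (C5 epimer of 11) | O=C1CC[C@@H]2C(=C1)CCC[C@]2(C)C(=O)OCC[Si](C)(C)C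
F5 | step 9 | 2‑methyl 5‑[2‑(trimethylsilyl)ethyl] (4aS,5S,8aR)‑5,8a‑dimethyl‑3,4,4a,5,6,7,8,8a‑octahydronaphthalene‑2,5‑dicarboxylate | C1=C(C(=O)OC)CC[C@H]2[C@]1(C)CCC[C@]2(C)C(=O)OCC[Si](C)(C)C
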